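**Plan**

- Retrosynthesis: the O7 acetal and a temporary C8 methoxy group come off last. Ring C is then cut at C2–C3 and O1–C8a into the ring B aldehyde and a ring A methyl ketone. Ring A goes back to 2-methylresorcinol by cutting C4a–acetyl, C6–prenyl and C5–O.
- Enabling feature: in ring A the methyl-bearing C8 is para to the C5 oxygen, and C8a lies between C8 and C4a. Oxidising the C5 phenol to the p-quinol methyl ether (sp3 C8) makes C5 a true ketone and C4a=C8a–O a vinylogous ester. With the enol silane of the C4 acetyl group, C3=C4(OSi)–C4a=C8a(OR) is then a 1-alkoxy-3-silyloxy-diene inside ring A.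
- Forward: ring B aldehyde by cross-coupling; ring A is fully substituted as an arene and dearomatised; ring C is closed onto it by a catalytic asymmetric formal hetero-Diels–Alder reaction with the aldehyde; ring A is re-aromatised with zinc and the last acetal is cleaved.
- Stereochemistry: C2 (S) comes from the chiral boron Lewis acid (Si-face attack on the aldehyde). The racemic C8 centre of the quinol is erased on re-aromatisation, so both epimers converge. The regiochemistry (O1 next to C8–CH3, prenyl at C6) follows from the single leaving group at C8a.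

Key step: step 9

Remark: the ethoxyethyl acetal carbon and the quinol carbon C8 are formed racemic and are removed later, so the intermediates that carry them are used as mixtures and drawn without configuration there; the sense of induction of the oxazaborolidinone is taken from its face-shielding model, and the mirror-image catalyst is used should a test aldol addition with benzaldehyde show the opposite sense.

**Route**

Step 1
Reactants: 1 2-methylbenzene-1,3-diol (2-methylresorcinol)
Product: 2 1,3-bis(methoxymethoxy)-2-methylbenzene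
Conditions: MOMCl (2.6 equiv), i-Pr2NEt, CH2Cl2, 0 °C to rt
Reagents that add atoms: chloromethyl methyl ether, COCCl
Why: Williamson-type O-alkylation of both phenols gives acetals that later direct the lithiations, supply the leaving group at C8a and mask O7.

Step 2
Reactants: 2 1,3-bis(methoxymethoxy)-2-methylbenzene
Product: 4 3,5-bis(methoxymethoxy)-4-methylphenol, via aryl pinacol boronate 3 (not isolated)
Conditions: [Ir(OMe)(cod)]2 (1.5 mol %), 4,4'-di-tert-butyl-2,2'-bipyridine (3 mol %), B2pin2 (1.0 equiv), THF, 80 °C; then 30% H2O2, aq. NaOH, 0 °C to rt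
Reagents that add atoms: hydrogen peroxide, OO; bis(pinacolato)diboron, CC1(C)OB(OC1(C)C)B1OC(C)(C)C(C)(C)O1 (its boron stays only in 3)
Why: Sterically controlled iridium-catalysed C–H borylation takes the only ring C–H without an ortho substituent (para to the methyl group), and boronate oxidation with aryl migration from boron to oxygen gives the phenol that becomes O5.

Step 3
Reactants: 4 3,5-bis(methoxymethoxy)-4-methylphenol
Product: 5 5-(1-ethoxyethoxy)-1,3-bis(methoxymethoxy)-2-methylbenzene
Conditions: ethyl vinyl ether (3 equiv), PPTS (5 mol %), CH2Cl2, rt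
Reagents that add atoms: ethyl vinyl ether, C=COCC
Why: Acid-catalysed addition of the phenol to the enol ether gives a mixed acetal that directs lithiation like the methoxymethyl groups but is cleaved by much weaker acid, so O5 stays distinguishable from O7 and O8a.

Step 4
Reactants: 5 5-(1-ethoxyethoxy)-1,3-bis(methoxymethoxy)-2-methylbenzene
Product: 7 1-(1-ethoxyethoxy)-3,5-bis(methoxymethoxy)-4-methyl-2-(3-methylbut-2-en-1-yl)benzene, via aryllithium 6 (not isolated)
Conditions: n-BuLi (1.1 equiv), THF, 0 °C; CuBr·SMe2 (10 mol %), prenyl bromide, −78 °C to rt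
Reagents that add atoms: 1-bromo-3-methylbut-2-ene (prenyl bromide), CC(C)=CCBr; butyllithium, [Li]CCCC (its lithium stays only in 6)
Why: Directed ortho-lithiation at one of the two equivalent C–H positions flanked by two acetal oxygens, followed by copper-catalysed SN2 allylation, places the prenyl group on the carbon that becomes C6.

Step 5
Reactants: 7 1-(1-ethoxyethoxy)-3,5-bis(methoxymethoxy)-4-methyl-2-(3-methylbut-2-en-1-yl)benzene
Product: 10 1-[2-hydroxy-4,6-bis(methoxymethoxy)-5-methyl-3-(3-methylbut-2-en-1-yl)phenyl]ethan-1-one, via aryllithium 8 (not isolated), via ethoxyethyl ketone 9 (not isolated)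
Conditions: n-BuLi (1.2 equiv), TMEDA, THF, 0 °C; MeC(O)N(OMe)Me, −78 °C to rt; H2O; then PPTS (10 mol %), MeOH, rt
Reagents that add atoms: N-methoxy-N-methylacetamide, CC(=O)N(C)OC; butyllithium, [Li]CCCC (its lithium stays only in 8)
Why: A second directed ortho-lithiation at the last ring C–H and acylation with the N-methoxy-N-methylamide (stable tetrahedral chelate, no over-addition) give the methyl ketone, and acetal exchange in methanol removes only the ethoxyethyl group, which frees the C5 hydroxyl group.

Step 6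
Reactants: 10 1-[2-hydroxy-4,6-bis(methoxymethoxy)-5-methyl-3-(3-methylbut-2-en-1-yl)phenyl]ethan-1-one
Product: 11 2-acetyl-4-methoxy-3,5-bis(methoxymethoxy)-4-methyl-6-(3-methylbut-2-en-1-yl)cyclohexa-2,5-dien-1-one
Conditions: PhI(OAc)2 (1.1 equiv), NaHCO3, MeOH–CH2Cl2, −20 to 0 °C
Reagents that add atoms: methanol, CO
Why: Oxidative dearomatisation of the phenol with the hypervalent iodine reagent and capture by methanol at the para carbon C8 gives the p-quinol methyl ether; capture at C6 instead would give an o-quinol ether with the same diene precursor and the same fate in step 10, so the site of capture is not critical.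

Step 7
Reactants: 11 2-acetyl-4-methoxy-3,5-bis(methoxymethoxy)-4-methyl-6-(3-methylbut-2-en-1-yl)cyclohexa-2,5-dien-1-one
Product: 13 4-methoxy-3,5-bis(methoxymethoxy)-4-methyl-6-(3-methylbut-2-en-1-yl)-2-[1-(trimethylsilyloxy)ethenyl]cyclohexa-2,5-dien-1-one, via lithium enolate 12 (not isolated)
Conditions: LiN(SiMe3)2 (1.1 equiv), THF, −78 °C; Me3SiCl (1.3 equiv), −78 to 0 °C; pentane, filtration, used crude
Reagents that add atoms: chlorotrimethylsilane, C[Si](C)(C)Cl; lithium bis(trimethylsilyl)amide, [Li]N([Si](C)(C)C)[Si](C)(C)C (its lithium stays only in 12)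
Why: Kinetic deprotonation of the acetyl methyl group, the only enolisable position of 11, and O-silylation give the enol silane, which with C4a=C8a–OCH2OCH3 forms the ring-embedded 1-alkoxy-3-silyloxy-1,3-diene.

Step 8
Reactants: 14 3-bromo-4-methoxybenzaldehyde
Product: 15 4-methoxy-3-(3-methylbut-2-en-1-yl)benzaldehyde
Conditions: tributyl(3-methylbut-2-en-1-yl)stannane (1.2 equiv), Pd(PPh3)4 (5 mol %), DMF, 90 °C
Reagents that add atoms: tributyl(3-methylbut-2-en-1-yl)stannane, CCCC[Sn](CCCC)(CCCC)CC=C(C)C
Why: Stille coupling of the aryl bromide with the prenylstannane forms the aryl–CH2 bond at the less hindered allyl terminus and leaves the aldehyde untouched.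

Step 9
Reactants: 13 4-methoxy-3,5-bis(methoxymethoxy)-4-methyl-6-(3-methylbut-2-en-1-yl)-2-[1-(trimethylsilyloxy)ethenyl]cyclohexa-2,5-dien-1-one; 15 4-methoxy-3-(3-methylbut-2-en-1-yl)benzaldehyde
Product: 17 (2S)-8-methoxy-2-[4-methoxy-3-(3-methylbut-2-en-1-yl)phenyl]-7-(methoxymethoxy)-8-methyl-6-(3-methylbut-2-en-1-yl)-2,3-dihydro-4H-chromene-4,5(8H)-dione (both C8 epimers), via aldol silyl ether 16 (not isolated)
Conditions: 13 (1.3 equiv), (4R)-2-butyl-4-(1H-indol-3-ylmethyl)-3-tosyl-1,3,2-oxazaborolidin-5-one (from N-tosyl-(R)-tryptophan and BuB(OH)2, 20 mol %), EtCN, −78 °C; then CF3CO2H (0.3 equiv), CH2Cl2, 0 °C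
Reagents that add atoms: none
Why: Proposed new method: the boron Lewis acid binds the aldehyde oxygen of 15 and the terminal CH2 carbon (the future C3) of the enol silane adds to the Si face of the aldehyde carbon (Mukaiyama aldol with silyl transfer to give 16, C2–C3 bond); under trifluoroacetic acid the C2 oxygen then adds to C8a, which is β to both the C4 and the C5 carbonyl group, and the C8a methoxymethoxy group leaves so that C4a=C8a is restored (O1–C8a bond), overall a stepwise formal hetero-Diels–Alder reaction. The closest known reaction type is the catalytic asymmetric aldol–dihydropyranone annulation of aldehydes with 1-alkoxy-3-silyloxybuta-1,3-dienes (Danishefsky-type dienes); new is that the diene sits in a p-quinol ether ring with a fully substituted C4a=C8a bond. Ring C closes by a 6-endo-trig oxa-Michael addition followed by β-elimination. The only new stereocentre, C2, is set by the catalyst, whose indolylmethyl group is expected to cover the Re face of the bound aldehyde, while the racemic C8 centre lies four bonds from the reacting carbon and is removed in step 10, so both C8 epimers of 17 are carried on together. The step needs O1 to bond to C8a and not to C5, which is secured because C5 is a ketone carbon that can only form a reversible hemiketal while C8a carries the one leaving group, and it needs ring closure to outrun ionisation of the p-methoxybenzylic silyl ether, for which the acid is kept substoichiometric, anhydrous and cold.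

Step 10
Reactants: 17 (2S)-8-methoxy-2-[4-methoxy-3-(3-methylbut-2-en-1-yl)phenyl]-7-(methoxymethoxy)-8-methyl-6-(3-methylbut-2-en-1-yl)-2,3-dihydro-4H-chromene-4,5(8H)-dione
Product: 18 (2S)-5-hydroxy-2-[4-methoxy-3-(3-methylbut-2-en-1-yl)phenyl]-7-(methoxymethoxy)-8-methyl-6-(3-methylbut-2-en-1-yl)-2,3-dihydro-4H-chromen-4-one
Conditions: Zn dust (10 equiv), AcOH–THF (1:4), 0 °C to rt
Reagents that add atoms: none
Why: Two-electron reduction of the cross-conjugated dienone with loss of the C8 methoxy group (reductive aromatisation of a quinol ether) returns ring A to the arene with the C5 hydroxyl group free, removes the C8 stereocentre of both epimers and does not touch C2.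

Step 11
Reactants: 18 (2S)-5-hydroxy-2-[4-methoxy-3-(3-methylbut-2-en-1-yl)phenyl]-7-(methoxymethoxy)-8-methyl-6-(3-methylbut-2-en-1-yl)-2,3-dihydro-4H-chromen-4-one
Product: 19 (2S)-5,7-dihydroxy-2-[4-methoxy-3-(3-methylbut-2-en-1-yl)phenyl]-8-methyl-6-(3-methylbut-2-en-1-yl)-2,3-dihydro-4H-chromen-4-one
Conditions: 3 M aq. HCl–MeOH (1:5), 45 °C
Reagents that add atoms: none
Why: Acid-catalysed acetal exchange (methoxymethyl ether cleavage) frees the C7 hydroxyl group under conditions in which a flavanone, which loses its C2 configuration by base-induced ring opening, is configurationally stable.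

**Compound list**

1 | 2-methylbenzene-1,3-diol | Cc1c(O)cccc1O | starting material
2 | 1,3-bis(methoxymethoxy)-2-methylbenzene | COCOc1cccc(OCOC)c1C | intermediate
3 | 2-[3,5-bis(methoxymethoxy)-4-methylphenyl]-4,4,5,5-tetramethyl-1,3,2-dioxaborolane | COCOc1cc(B2OC(C)(C)C(C)(C)O2)cc(OCOC)c1C | intermediate
4 | 3,5-bis(methoxymethoxy)-4-methylphenol | COCOc1cc(O)cc(OCOC)c1C | intermediate
5 | 5-(1-ethoxyethoxy)-1,3-bis(methoxymethoxy)-2-methylbenzene (racemic) | CCOC(C)Oc1cc(OCOC)c(C)c(OCOC)c1 | intermediate
6 | [2-(1-ethoxyethoxy)-4,6-bis(methoxymethoxy)-5-methylphenyl]lithium | CCOC(C)Oc1cc(OCOC)c(C)c(OCOC)c1[Li] | intermediate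
7 | 1-(1-ethoxyethoxy)-3,5-bis(methoxymethoxy)-4-methyl-2-(3-methylbut-2-en-1-yl)benzene | CCOC(C)Oc1cc(OCOC)c(C)c(OCOC)c1CC=C(C)C | intermediate
8 | [2-(1-ethoxyethoxy)-4,6-bis(methoxymethoxy)-5-methyl-3-(3-methylbut-2-en-1-yl)phenyl]lithium | CCOC(C)Oc1c([Li])c(OCOC)c(C)c(OCOC)c1CC=C(C)C | intermediate
9 | 1-[2-(1-ethoxyethoxy)-4,6-bis(methoxymethoxy)-5-methyl-3-(3-methylbut-2-en-1-yl)phenyl]ethan-1-one | CCOC(C)Oc1c(C(C)=O)c(OCOC)c(C)c(OCOC)c1CC=C(C)C | intermediate
10 | 1-[2-hydroxy-4,6-bis(methoxymethoxy)-5-methyl-3-(3-methylbut-2-en-1-yl)phenyl]ethan-1-one | CC(=O)c1c(O)c(CC=C(C)C)c(OCOC)c(C)c1OCOC | intermediate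
11 | 2-acetyl-4-methoxy-3,5-bis(methoxymethoxy)-4-methyl-6-(3-methylbut-2-en-1-yl)cyclohexa-2,5-dien-1-one (racemic) | CC(=O)C1=C(OCOC)C(C)(OC)C(OCOC)=C(CC=C(C)C)C1=O | intermediate
12 | lithium enolate of 11 at the acetyl group | [Li]OC(=C)C1=C(OCOC)C(C)(OC)C(OCOC)=C(CC=C(C)C)C1=O | intermediate
13 | 4-methoxy-3,5-bis(methoxymethoxy)-4-methyl-6-(3-methylbut-2-en-1-yl)-2-[1-(trimethylsilyloxy)ethenyl]cyclohexa-2,5-dien-1-one (racemic) | C=C(O[Si](C)(C)C)C1=C(OCOC)C(C)(OC)C(OCOC)=C(CC=C(C)C)C1=O | intermediate
14 | 3-bromo-4-methoxybenzaldehyde | COc1ccc(C=O)cc1Br | starting material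
15 | 4-methoxy-3-(3-methylbut-2-en-1-yl)benzaldehyde | COc1ccc(C=O)cc1CC=C(C)C | intermediate
16 | 4-methoxy-2-[(3S)-3-[4-methoxy-3-(3-methylbut-2-en-1-yl)phenyl]-3-(trimethylsilyloxy)propanoyl]-3,5-bis(methoxymethoxy)-4-methyl-6-(3-methylbut-2-en-1-yl)cyclohexa-2,5-dien-1-one (both C4 epimers of the ring) | COc1ccc([C@@H](O[Si](C)(C)C)CC(=O)C2=C(OCOC)C(C)(OC)C(OCOC)=C(CC=C(C)C)C2=O)cc1CC=C(C)C | intermediate
17 | (2S)-8-methoxy-2-[4-methoxy-3-(3-methylbut-2-en-1-yl)phenyl]-7-(methoxymethoxy)-8-methyl-6-(3-methylbut-2-en-1-yl)-2,3-dihydro-4H-chromene-4,5(8H)-dione (both C8 epimers) | COc1ccc([C@@H]2CC(=O)C3=C(O2)C(C)(OC)C(OCOC)=C(CC=C(C)C)C3=O)cc1CC=C(C)C | intermediate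
18 | (2S)-5-hydroxy-2-[4-methoxy-3-(3-methylbut-2-en-1-yl)phenyl]-7-(methoxymethoxy)-8-methyl-6-(3-methylbut-2-en-1-yl)-2,3-dihydro-4H-chromen-4-one | COc1ccc([C@@H]2CC(=O)c3c(O)c(CC=C(C)C)c(OCOC)c(C)c3O2)cc1CC=C(C)C | intermediate
19 | (2S)-5,7-dihydroxy-2-[4-methoxy-3-(3-methylbut-2-en-1-yl)phenyl]-8-methyl-6-(3-methylbut-2-en-1-yl)-2,3-dihydro-4H-chromen-4-one | COc1ccc([C@@H]2CC(=O)c3c(O)c(CC=C(C)C)c(O)c(C)c3O2)cc1CC=C(C)C | target

**Step count and risks**

Total step count: 11. Longest linear sequence: 10 steps (steps 1–7 and 9–11, from 2-methylresorcinol).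

Steps most likely to fail:

1. Step 9 (the proposed new method). The basic dienone oxygen of 13 may hold the boron catalyst so that the aldol addition stalls, facial selectivity may be poor on this new diene class, or the silyl ether may ionise at the benzylic carbon before it closes. The fallback uses known chemistry, sets out from 10 and returns at 18: ring C is closed on the aromatic ring by aldol addition and Mitsunobu etherification in place of the annulation.
   - O-Allylation of 10 (allyl bromide, K2CO3, DMF) gives the allyl ether F1.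
   - The methoxymethyl group ortho to the acetyl group, now the only chelation-activated acetal, is cleaved selectively (HCl cat., MeOH, 0 °C) to give the phenol F2, whose free oxygen is the one next to the C-methyl group.
   - Me3SiOTf/Et3N gives the aryl silyl ether–enol silane F3.
   - A Mukaiyama aldol addition to 15 under the mirror-image oxazaborolidinone (Re-face attack) gives the (R)-configured bis-silyl aldol F4 and, after citric acid in methanol, the (R)-β-hydroxy ketone F5.
   - Mitsunobu cyclisation (PPh3, DIAD, THF, 0 °C) closes the O1–C2 bond with inversion to give the (S)-flavanone allyl ether F6.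
   - Pd(PPh3)4/morpholine removes the allyl group and gives 18.

2. Step 6. The electrophilic iodine reagent or the phenoxonium ion may be intercepted by the electron-rich trisubstituted double bond of the C6 prenyl group (oxidative cyclisation onto O5) instead of methanol adding to the ring. The fallback sets out from 5 and returns at 11: the side chain is carried through the oxidation as a plain allyl group, whose monosubstituted double bond is far less nucleophilic, and is turned into the prenyl group afterwards by olefin cross-metathesis.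
   - Lithiation of 5 (which gives 6 as in step 4) and copper-catalysed allylation with allyl bromide give the allyl arene F7.
   - A second lithiation to the aryllithium F8, acylation with N-methoxy-N-methylacetamide to the ethoxyethyl ketone F9 and PPTS/MeOH give the phenol F10.
   - PhI(OAc)2/MeOH gives the allyl quinol ether F11.
   - Cross-metathesis with 2-methylbut-2-ene (second-generation Grubbs catalyst, RuCl2(=CHPh)(H2IMes)(PCy3), CH2Cl2, 40 °C) gives 11.

3. Step 11. Under the acid needed for an aryl methoxymethyl ether, the C5 or C7 hydroxyl group may add to the protonated C6 prenyl double bond (chroman formation), and long heating may open ring C. The fallback sets out from 17 and returns at 19: the acetal is removed one stage earlier, while O7 is still a vinylogous ester oxygen and its methoxymethyl group is a far more labile acylal-type acetal, and the reduction is done last.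
   - Brief treatment of 17 with dilute aqueous HCl in THF at 0 °C gives the vinylogous acid F12.
   - Zn/AcOH–THF then gives 19 directly.

Further compounds

F1 | step 9 | 1-[4,6-bis(methoxymethoxy)-5-methyl-3-(3-methylbut-2-en-1-yl)-2-(prop-2-en-1-yloxy)phenyl]ethan-1-one | CC(=O)c1c(OCC=C)c(CC=C(C)C)c(OCOC)c(C)c1OCOC
F2 | step 9 | 1-[2-hydroxy-4-(methoxymethoxy)-3-methyl-5-(3-methylbut-2-en-1-yl)-6-(prop-2-en-1-yloxy)phenyl]ethan-1-one | CC(=O)c1c(OCC=C)c(CC=C(C)C)c(OCOC)c(C)c1O
F3 | step 9 | {3-(methoxymethoxy)-2-methyl-4-(3-methylbut-2-en-1-yl)-5-(prop-2-en-1-yloxy)-6-[1-(trimethylsilyloxy)ethenyl]phenoxy}trimethylsilane | C=C(O[Si](C)(C)C)c1c(OCC=C)c(CC=C(C)C)c(OCOC)c(C)c1O[Si](C)(C)C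
F4 | step 9 | (3R)-3-[4-methoxy-3-(3-methylbut-2-en-1-yl)phenyl]-1-[4-(methoxymethoxy)-3-methyl-5-(3-methylbut-2-en-1-yl)-6-(prop-2-en-1-yloxy)-2-(trimethylsilyloxy)phenyl]-3-(trimethylsilyloxy)propan-1-one | COc1ccc([C@H](O[Si](C)(C)C)CC(=O)c2c(OCC=C)c(CC=C(C)C)c(OCOC)c(C)c2O[Si](C)(C)C)cc1CC=C(C)C
F5 | step 9 | (3R)-3-hydroxy-1-[2-hydroxy-4-(methoxymethoxy)-3-methyl-5-(3-methylbut-2-en-1-yl)-6-(prop-2-en-1-yloxy)phenyl]-3-[4-methoxy-3-(3-methylbut-2-en-1-yl)phenyl]propan-1-one | COc1ccc([C@H](O)CC(=O)c2c(OCC=C)c(CC=C(C)C)c(OCOC)c(C)c2O)cc1CC=C(C)C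
F6 | step 9 | (2S)-2-[4-methoxy-3-(3-methylbut-2-en-1-yl)phenyl]-7-(methoxymethoxy)-8-methyl-6-(3-methylbut-2-en-1-yl)-5-(prop-2-en-1-yloxy)-2,3-dihydro-4H-chromen-4-one | COc1ccc([C@@H]2CC(=O)c3c(OCC=C)c(CC=C(C)C)c(OCOC)c(C)c3O2)cc1CC=C(C)C
F7 | step 6 | 1-(1-ethoxyethoxy)-3,5-bis(methoxymethoxy)-4-methyl-2-(prop-2-en-1-yl)benzene | CCOC(C)Oc1cc(OCOC)c(C)c(OCOC)c1CC=C
F8 | step 6 | [2-(1-ethoxyethoxy)-4,6-bis(methoxymethoxy)-5-methyl-3-(prop-2-en-1-yl)phenyl]lithium | CCOC(C)Oc1c([Li])c(OCOC)c(C)c(OCOC)c1CC=C
F9 | step 6 | 1-[2-(1-ethoxyethoxy)-4,6-bis(methoxymethoxy)-5-methyl-3-(prop-2-en-1-yl)phenyl]ethan-1-one | CCOC(C)Oc1c(C(C)=O)c(OCOC)c(C)c(OCOC)c1CC=C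
F10 | step 6 | 1-[2-hydroxy-4,6-bis(methoxymethoxy)-5-methyl-3-(prop-2-en-1-yl)phenyl]ethan-1-one | CC(=O)c1c(O)c(CC=C)c(OCOC)c(C)c1OCOC
F11 | step 6 | 2-acetyl-4-methoxy-3,5-bis(methoxymethoxy)-4-methyl-6-(prop-2-en-1-yl)cyclohexa-2,5-dien-1-one | CC(=O)C1=C(OCOC)C(C)(OC)C(OCOC)=C(CC=C)C1=O
F12 | step 11 | (2S)-7-hydroxy-8-methoxy-2-[4-methoxy-3-(3-methylbut-2-en-1-yl)phenyl]-8-methyl-6-(3-methylbut-2-en-1-yl)-2,3-dihydro-4H-chromene-4,5(8H)-dione | COc1ccc([C@@H]2CC(=O)C3=C(O2)C(C)(OC)C(O)=C(CC=C(C)C)C3=O)cc1CC=C(C)C
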